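The γ-aryl butyrolactone ring (C1, O2, C3, C3a, C6a of the furo[3,4-c]furan-1-one) is opened at O2–C3 and C3a–C6a. The key step exploits two features: C6a is alpha to the carboxyl carbon, and C3 is benzylic to the trioxygenated ring. One photoredox radical–polar crossover closes both rings. A C6a radical cyclises 5-exo onto an E-cinnamyl ether, the C3 benzylic radical is oxidised to the cation, and the acyl oxygen captures it while the chiral auxiliary departs. The precursor is an acyclic alpha-bromo-beta-(cinnamyloxy) imide. Its one lasting stereocentre (C6), set by an Evans bromoacetate aldol, directs C6a, C3a and C3.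

Key step: step 8

Remark on the chemistry: atoms are numbered as in tetrahydro-1H,3H-furo[3,4-c]furan-1-one (C1 carbonyl, O2, C3 bearing the trihydroxyphenyl ring, C3a, C4 methylene, O5, C6 bearing the dihydroxyphenyl ring, C6a). The target is read as the (3S,3aR,6S,6aS) isomer, cis-fused, with both aryl groups on the convex face. TBS = tert-butyldimethylsilyl.

Step 1
Reactants: 1 3,4-dihydroxybenzaldehyde
Product: 2 3,4-bis(tert-butyldimethylsilyloxy)benzaldehyde
Conditions: TBSCl, imidazole, DMF, rt
Reagents that add atoms: tert-butyldimethylsilyl chloride (TBSCl), CC(C)(C)[Si](C)(C)Cl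
Why: Imidazole-promoted silyl ether formation masks the oxidation-prone catechol with groups that should tolerate boron enolates, catalytic acid, ruthenium carbenes and single-electron transfer and that leave with fluoride at the end; no stereocentre is involved.

Step 2
Reactants: 3 (S)-4-benzyloxazolidin-2-one; 4 bromoacetyl bromide
Product: 6 (S)-4-benzyl-3-(2-bromoacetyl)oxazolidin-2-one, via N-lithio oxazolidinone 5 (not isolated)
Conditions: n-BuLi, THF, −78 °C; then 4, −78 to 0 °C
Reagents that add atoms: none
Why: N-acylation of the lithiated oxazolidinone by the acyl bromide should outrun substitution at the primary C–Br bond at low temperature, and the auxiliary stereocentre is not touched.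

Step 3
Reactants: 6 (S)-4-benzyl-3-(2-bromoacetyl)oxazolidin-2-one; 2 3,4-bis(tert-butyldimethylsilyloxy)benzaldehyde
Product: 9 (S)-4-benzyl-3-{(2S,3R)-2-bromo-3-[3,4-bis(TBSO)phenyl]-3-hydroxypropanoyl}oxazolidin-2-one (syn-bromohydrin imide), via Z-dibutylboron enolate 7 (not isolated), via dibutylboron aldolate 8 (not isolated)
Conditions: Bu2BOTf, Et3N, Et2O, −78 to 0 °C; 2, −78 to 0 °C; then H2O2, MeOH, pH 7 buffer, 0 °C
Reagents that add atoms: none
Why: Evans syn-aldol reaction: the Z-boron enolate reacts through a Zimmerman–Traxler chair in which the benzyl group of the dipole-aligned (S)-auxiliary blocks one enolate face, which should set the carbinol carbon (the future C6) in the required sense and the bromine-bearing carbon syn to it, the bromine serving both as the enolate substituent needed for high facial control and as the later radical trigger.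

Step 4
Reactants: 9 syn-bromohydrin imide; 10 allyl 2,2,2-trichloroacetimidate
Product: 11 (S)-3-{(2S,3R)-3-(allyloxy)-2-bromo-3-[3,4-bis(TBSO)phenyl]propanoyl}-4-benzyloxazolidin-2-one
Conditions: TfOH (cat.), CH2Cl2–cyclohexane, 0 °C
Reagents that add atoms: none
Why: Brønsted acid-catalysed O-alkylation with a trichloroacetimidate forms the ether without base, which would close the bromohydrin to an epoxide or start a retro-aldol reaction, and because the carbinol C–O bond is never broken both stereocentres are retained.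

Step 5
Reactants: 12 3,4,5-trihydroxybenzaldehyde
Product: 13 3,4,5-tris(tert-butyldimethylsilyloxy)benzaldehyde
Conditions: TBSCl, imidazole, DMF, rt
Reagents that add atoms: tert-butyldimethylsilyl chloride (TBSCl), CC(C)(C)[Si](C)(C)Cl
Why: Imidazole-promoted silyl ether formation protects all three pyrogallol hydroxyl groups and keeps them as donors that will later stabilise the benzylic radical and cation; no stereocentre is involved.

Step 6
Reactants: 13 3,4,5-tris(tert-butyldimethylsilyloxy)benzaldehyde
Product: 14 3,4,5-tris(tert-butyldimethylsilyloxy)styrene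
Conditions: MePPh3Br, n-BuLi, THF, 0 °C; then 13, 0 °C to rt
Reagents that add atoms: methyltriphenylphosphonium bromide, C[P+](c1ccccc1)(c1ccccc1)c1ccccc1.[Br-]
Why: Wittig methylenation of a non-enolisable aromatic aldehyde should be clean, the ylide being preformed so that no free base attacks the aryl silyl ethers; no stereocentre is formed.

Step 7
Reactants: 11 allyl ether imide; 14 3,4,5-tris(tert-butyldimethylsilyloxy)styrene
Product: 15 (S)-4-benzyl-3-{(2S,3R)-2-bromo-3-[3,4-bis(TBSO)phenyl]-3-[(E)-3-(3,4,5-tris(TBSO)phenyl)allyloxy]propanoyl}oxazolidin-2-one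
Conditions: second-generation Hoveyda–Grubbs catalyst RuCl2(H2IMes)(=CH-C6H4-2-OiPr) (cat.), 14 (excess), CH2Cl2, 40 °C
Reagents that add atoms: none
Why: Olefin cross-metathesis of a terminal allyl ether with a slowly homodimerising styrene should give the thermodynamically favoured E-cinnamyl ether with loss of ethylene, while the C–Br bond, the imide and both stereocentres are spectators at this temperature.

Step 8
Reactants: 15 alpha-bromo-beta-(cinnamyloxy) imide
Product: 17 (3S,3aR,6S,6aS)-6-[3,4-bis(TBSO)phenyl]-3-[3,4,5-tris(TBSO)phenyl]tetrahydro-1H,3H-furo[3,4-c]furan-1-one, via bicyclic acyloxonium bromide 16 (not isolated)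
Conditions: fac-Ir(ppy)3 (cat.), K2HPO4, H2O (10 equiv), MeCN–CH2Cl2, 450 nm LEDs, rt, degassed
Reagents that add atoms: water, O
Why: Excited fac-Ir(ppy)3 reduces the C–Br bond of 15 by one electron, the alpha-acyl radical at C6a adds to the near alkene carbon (C3a–C6a bond), tetravalent iridium oxidises the new C3 benzylic radical to the cation, the imide acyl oxygen captures it (O2–C3 bond) to give 16, and water collapses 16 to lactone 17 with release of the oxazolidinone. The closest known reaction types are the photoredox carbolactonisation of styrenes with alpha-bromocarbonyl compounds, itself a redox-neutral relative of the Mn(OAc)3 lactone annulation, and the halolactonisation of unsaturated N-acyloxazolidinones in which the auxiliary is expelled. The tetrahydrofuran ring closes by 5-exo-trig radical cyclisation and the lactone ring by five-membered capture of a benzylic cation by the carbonyl oxygen, which is geometrically possible only in the cis-fused sense and so filters out any trans-cyclised material. C6a and C3a are controlled by the C6 stereocentre through a chair-like Beckwith–Houk transition state with the C6 aryl group pseudoequatorial, the acyl group anti to it and the styryl arm trans to it across the ring, three preferences that all converge on the 6,6a-trans, 3a,6a-cis array. C3 is controlled by the newly formed ring, because the planar cation closes in the rotamer that turns the bulky aryl group away from the C4 methylene and onto the convex face. The step needs 5-exo rather than 6-endo addition, secured by the aryl group on the far alkene carbon, and oxidation rather than hydrogen abstraction of the second radical, secured by the three silyloxy donors; the C–Br configuration and the alkene geometry are erased and do not matter.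

Step 9
Reactants: 17 penta-TBS furofuranone
Product: 18 (3S,3aR,6S,6aS)-6-(3,4-dihydroxyphenyl)-3-(3,4,5-trihydroxyphenyl)tetrahydro-1H,3H-furo[3,4-c]furan-1-one (CNP0290035.1)
Conditions: Et3N·3HF, THF, rt, argon
Reagents that add atoms: none
Why: Fluoride-driven cleavage of the five aryl silyl ethers (Si–F bond formation) in a slightly acidic medium keeps the catechol and pyrogallol rings protonated and thus safe from aerobic oxidation, and is too mild to open the lactone, enolise C6a or ionise the benzylic C–O bonds, so all four stereocentres persist.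

Compound list
1 | 3,4-dihydroxybenzaldehyde | O=Cc1ccc(O)c(O)c1 | starting material
2 | 3,4-bis(tert-butyldimethylsilyloxy)benzaldehyde | O=Cc1ccc(O[Si](C)(C)C(C)(C)C)c(O[Si](C)(C)C(C)(C)C)c1 | intermediate
3 | (S)-4-benzyloxazolidin-2-one | O=C1N[C@@H](Cc2ccccc2)CO1 | starting material
4 | bromoacetyl bromide | O=C(Br)CBr | starting material
5 | N-lithio (S)-4-benzyloxazolidin-2-one | [Li]N1[C@@H](Cc2ccccc2)COC1=O | intermediate
6 | (S)-4-benzyl-3-(2-bromoacetyl)oxazolidin-2-one | O=C1OC[C@H](Cc2ccccc2)N1C(=O)CBr | intermediate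
7 | Z-dibutylboron enolate of 6 | O=C1OC[C@H](Cc2ccccc2)N1/C(OB(CCCC)CCCC)=C/Br | intermediate
8 | dibutylboron aldolate, (2S,3R) | O=C1OC[C@H](Cc2ccccc2)N1C(=O)[C@@H](Br)[C@H](OB(CCCC)CCCC)c3ccc(O[Si](C)(C)C(C)(C)C)c(O[Si](C)(C)C(C)(C)C)c3 | intermediate
9 | (S)-4-benzyl-3-{(2S,3R)-2-bromo-3-[3,4-bis(TBSO)phenyl]-3-hydroxypropanoyl}oxazolidin-2-one | O=C1OC[C@H](Cc2ccccc2)N1C(=O)[C@@H](Br)[C@H](O)c3ccc(O[Si](C)(C)C(C)(C)C)c(O[Si](C)(C)C(C)(C)C)c3 | intermediate
10 | allyl 2,2,2-trichloroacetimidate | C=CCOC(=N)C(Cl)(Cl)Cl | starting material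
11 | (S)-3-{(2S,3R)-3-(allyloxy)-2-bromo-3-[3,4-bis(TBSO)phenyl]propanoyl}-4-benzyloxazolidin-2-one | O=C1OC[C@H](Cc2ccccc2)N1C(=O)[C@@H](Br)[C@H](OCC=C)c3ccc(O[Si](C)(C)C(C)(C)C)c(O[Si](C)(C)C(C)(C)C)c3 | intermediate
12 | 3,4,5-trihydroxybenzaldehyde | O=Cc1cc(O)c(O)c(O)c1 | starting material
13 | 3,4,5-tris(tert-butyldimethylsilyloxy)benzaldehyde | O=Cc1cc(O[Si](C)(C)C(C)(C)C)c(O[Si](C)(C)C(C)(C)C)c(O[Si](C)(C)C(C)(C)C)c1 | intermediate
14 | 3,4,5-tris(tert-butyldimethylsilyloxy)styrene | C=Cc1cc(O[Si](C)(C)C(C)(C)C)c(O[Si](C)(C)C(C)(C)C)c(O[Si](C)(C)C(C)(C)C)c1 | intermediate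
15 | (S)-4-benzyl-3-{(2S,3R)-2-bromo-3-[3,4-bis(TBSO)phenyl]-3-[(E)-3-(3,4,5-tris(TBSO)phenyl)allyloxy]propanoyl}oxazolidin-2-one | O=C1OC[C@H](Cc2ccccc2)N1C(=O)[C@@H](Br)[C@H](OC/C=C/c3cc(O[Si](C)(C)C(C)(C)C)c(O[Si](C)(C)C(C)(C)C)c(O[Si](C)(C)C(C)(C)C)c3)c4ccc(O[Si](C)(C)C(C)(C)C)c(O[Si](C)(C)C(C)(C)C)c4 | intermediate
16 | bicyclic acyloxonium bromide (C1 still bears the oxazolidinone nitrogen; O2–C3 and C3a–C6a already formed) | O=C1OC[C@H](Cc2ccccc2)N1C3=[O+][C@H](c4cc(O[Si](C)(C)C(C)(C)C)c(O[Si](C)(C)C(C)(C)C)c(O[Si](C)(C)C(C)(C)C)c4)[C@H]5CO[C@H](c6ccc(O[Si](C)(C)C(C)(C)C)c(O[Si](C)(C)C(C)(C)C)c6)[C@@H]35.[Br-] | intermediate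
17 | (3S,3aR,6S,6aS)-6-[3,4-bis(TBSO)phenyl]-3-[3,4,5-tris(TBSO)phenyl]tetrahydro-1H,3H-furo[3,4-c]furan-1-one | O=C1O[C@H](c2cc(O[Si](C)(C)C(C)(C)C)c(O[Si](C)(C)C(C)(C)C)c(O[Si](C)(C)C(C)(C)C)c2)[C@H]2CO[C@H](c3ccc(O[Si](C)(C)C(C)(C)C)c(O[Si](C)(C)C(C)(C)C)c3)[C@@H]12 | intermediate
18 | (3S,3aR,6S,6aS)-6-(3,4-dihydroxyphenyl)-3-(3,4,5-trihydroxyphenyl)tetrahydro-1H,3H-furo[3,4-c]furan-1-one | O=C1O[C@H](c2cc(O)c(O)c(O)c2)[C@H]2CO[C@H](c3ccc(O)c(O)c3)[C@@H]12 | target

Total step count: 9. Longest linear sequence: 6 steps (steps 2, 3, 4, 7, 8, 9; the branch through step 1 is equally long).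

Steps most likely to fail

Risk 1, step 8.
- **What may go wrong:** The second radical may be oxidised too slowly, so that hydrogen abstraction or oligomerisation competes. Base may induce loss of the cinnamyloxy group before electron transfer. The ring closure may be only partly cis-selective, or the capture of the cation only partly face-selective.
- **Fallback:** It sets out from 15, comes back at 17, and splits the event into two known operations. Copper-catalysed bromine atom-transfer radical cyclisation (CuBr, tris(2-pyridylmethyl)amine, CH2Cl2, rt to 40 °C) should give the cyclised benzylic bromide F1 as a mixture of epimers at the C–Br carbon. Silver-assisted ionisation (AgOTf, H2O, acetone, 0 °C) then lets the cis-disposed imide carbonyl close the lactone with loss of the auxiliary to give 17.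

Risk 2, step 4.
- **What may go wrong:** Acid may ionise the electron-rich benzylic carbinol and erode configuration at the future C6. Retro-aldol cleavage may occur. Alkylation of a hindered, inductively deactivated hydroxyl group may be sluggish.
- **Fallback:** It sets out from F9 and 2, comes back at 17, and forms the benzylic C–O bond by alkene alkoxybromination instead of O-alkylation.
  - Arbuzov reaction of the bromoacetyl imide F9 (made by the method of step 2 from the required enantiomer of 4-benzyloxazolidin-2-one) with P(OEt)3 should give the phosphonoacetyl imide F2.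
  - Horner–Wadsworth–Emmons olefination of 2 under Masamune–Roush conditions (LiCl, iPr2NEt, MeCN) should give the E-enoyl imide F3.
  - NBS, allyl alcohol and Yb(OTf)3 (cat.) should add bromine and allyloxy anti, with oxygen at the benzylic carbon and the chelated auxiliary, of whichever enantiomeric series gives the (2R,3R) adduct, biasing the face. Chromatographic separation of the diastereomers should deliver the anti-bromo allyl ether F4, whose acyl chain is the C2 epimer of that in 11.
  - Because C2 becomes a planar radical, F4 serves equally well. Cross-metathesis with 14 under the conditions of step 7 should give the cinnamyl ether F5, and the conditions of step 8 should convert it into 17.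

Risk 3, step 7.
- **What may go wrong:** Styrene homodimerisation may outrun the cross reaction. Ruthenium hydrides may isomerise the allyl ether to an enol ether. Ruthenium may initiate bromine atom transfer at the alpha-bromo imide.
- **Fallback:** It sets out from 13 and 9, comes back at 15, and brings in the whole cinnamyl unit preformed.
  - Wittig olefination of 13 with Ph3P=CHCO2Et should give the ethyl cinnamate F6.
  - Reduction with iBu2AlH (CH2Cl2, −78 °C) should give the cinnamyl alcohol F7.
  - Cl3CCN with DBU (cat.) should give the cinnamyl trichloroacetimidate F8.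
  - Acid-catalysed etherification of 9 with F8 (TMSOTf cat., CH2Cl2, −40 °C) should give 15 directly. The conjugated linear ether is favoured over the branched one.

Further compounds
F1 | step 8 | (S)-4-benzyl-3-{(2S,3S,4R)-4-[bromo(3,4,5-tris(TBSO)phenyl)methyl]-2-[3,4-bis(TBSO)phenyl]tetrahydrofuran-3-carbonyl}oxazolidin-2-one, both epimers at the C–Br carbon | O=C1OC[C@H](Cc2ccccc2)N1C(=O)[C@@H]3[C@@H](c4ccc(O[Si](C)(C)C(C)(C)C)c(O[Si](C)(C)C(C)(C)C)c4)OC[C@@H]3C(Br)c5cc(O[Si](C)(C)C(C)(C)C)c(O[Si](C)(C)C(C)(C)C)c(O[Si](C)(C)C(C)(C)C)c5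
F2 | step 4 | 4-benzyl-3-[2-(diethoxyphosphoryl)acetyl]oxazolidin-2-one | O=C1OCC(Cc2ccccc2)N1C(=O)CP(=O)(OCC)OCC
F3 | step 4 | 4-benzyl-3-{(E)-3-[3,4-bis(TBSO)phenyl]acryloyl}oxazolidin-2-one | O=C1OCC(Cc2ccccc2)N1C(=O)/C=C/c3ccc(O[Si](C)(C)C(C)(C)C)c(O[Si](C)(C)C(C)(C)C)c3
F4 | step 4 | 3-{(2R,3R)-3-(allyloxy)-2-bromo-3-[3,4-bis(TBSO)phenyl]propanoyl}-4-benzyloxazolidin-2-one | O=C1OCC(Cc2ccccc2)N1C(=O)[C@H](Br)[C@H](OCC=C)c3ccc(O[Si](C)(C)C(C)(C)C)c(O[Si](C)(C)C(C)(C)C)c3
F5 | step 4 | 4-benzyl-3-{(2R,3R)-2-bromo-3-[3,4-bis(TBSO)phenyl]-3-[(E)-3-(3,4,5-tris(TBSO)phenyl)allyloxy]propanoyl}oxazolidin-2-one | O=C1OCC(Cc2ccccc2)N1C(=O)[C@H](Br)[C@H](OC/C=C/c3cc(O[Si](C)(C)C(C)(C)C)c(O[Si](C)(C)C(C)(C)C)c(O[Si](C)(C)C(C)(C)C)c3)c4ccc(O[Si](C)(C)C(C)(C)C)c(O[Si](C)(C)C(C)(C)C)c4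
F6 | step 7 | ethyl (E)-3-[3,4,5-tris(TBSO)phenyl]acrylate | CCOC(=O)/C=C/c1cc(O[Si](C)(C)C(C)(C)C)c(O[Si](C)(C)C(C)(C)C)c(O[Si](C)(C)C(C)(C)C)c1
F7 | step 7 | (E)-3-[3,4,5-tris(TBSO)phenyl]prop-2-en-1-ol | OC/C=C/c1cc(O[Si](C)(C)C(C)(C)C)c(O[Si](C)(C)C(C)(C)C)c(O[Si](C)(C)C(C)(C)C)c1
F8 | step 7 | (E)-3-[3,4,5-tris(TBSO)phenyl]allyl 2,2,2-trichloroacetimidate | N=C(OC/C=C/c1cc(O[Si](C)(C)C(C)(C)C)c(O[Si](C)(C)C(C)(C)C)c(O[Si](C)(C)C(C)(C)C)c1)C(Cl)(Cl)Cl
F9 | step 4 | 4-benzyl-3-(2-bromoacetyl)oxazolidin-2-one (one enantiomer; auxiliary stereochemistry not shown here or in F2–F5) | O=C1OCC(Cc2ccccc2)N1C(=O)CBr
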